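**Strategy.** The 33-membered lactone ring of the target (C1 carbonyl to C32 on the ring oxygen, 31 unbranched CH2 groups, no stereocentre) is cut into the 16 carbons of the 17-membered musk lactone isoambrettolide 1 and two C8 units from cis-cyclooctene 2. One three-component ring-expansion metathesis splices both cyclooctenes into the lactone alkene, forming the C9=C10, C17=C18 and C25=C26 bonds and the macrocycle. The step exploits the featureless polymethylene run C2–C31, which tolerates alkenes in any position and geometry because hydrogenation erases them. The precursors are the two commercial cycloalkenes, used as bought.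

Key step: step 1

Assumption: commercial isoambrettolide is drawn as the E isomer of its C9=C10 alkene; an E/Z mixture serves equally, since no alkene survives step 2.

Design remarks:
- Atom count: C16H28O2 (1) + 2 C8H14 (2) = C32H56O2 (4); adding 3 H2 gives C32H62O2 (5). Both steps are pure additions with no co-product.
- The concentration is set just below the critical concentration for polymer, not at extreme dilution. At extreme dilution the ring–ring equilibrium should drift toward the smallest strain-free rings (recovered 1 and the hydrocarbon cyclic dimer of 2).
- Work-up runs in two stages. Silica separates by number of ester groups: hydrocarbon cyclooligomers of 2 first, then monolactones, then dilactones. Size exclusion then resolves the monolactone homologues C16 (1), C24 (3), C32 (4) and C40.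
- Every off-target fraction belongs to the same equilibrium manifold and is returned to the next run.

**Step 1**
Reactants: 1 (E)-oxacycloheptadec-10-en-2-one (isoambrettolide); 2 cis-cyclooctene (2 equiv)
Product: 4 (10E,18E,26E)-oxacyclotritriaconta-10,18,26-trien-2-one, via 25-membered dienolide 3 (not isolated)
Conditions: 2 (2 equiv, syringe pump), second-generation Grubbs catalyst RuCl2(=CHPh)(PCy3)(H2IMes) (2 mol%), 1,4-benzoquinone (10 mol%), CH2Cl2 (about 5 mM in 1), 40 °C, monitored by GC and SEC; then ethyl vinyl ether; SiO2, then preparative size-exclusion chromatography
Reagents that add atoms: none
Why: Proposed new method: the ruthenium benzylidene opens strained cis-cyclooctene, the resulting alkylidene cross-metathesises with the C9=C10 alkene of 1 or takes up a second cyclooctene, and the chain-end alkylidene then back-bites on the distal alkene of its own chain, so that two C8 units are spliced between C9 and C10 of the lactone with new C9=C10, C17=C18 and C25=C26 bonds. The closest known reaction types are ring-expansion metathesis of cycloalkenes with acyclic dienes and the ring-opening–ring-closing equilibration of macrocyclic olefins; what is unproven is stopping the insertion at exactly two units. The 33-membered ring is closed by intramolecular metathesis of the alkylidene onto a remote internal alkene (macrocyclic ring-closing metathesis by back-biting), which should win over chain growth because the total alkene concentration lies below the critical concentration for polymer. No stereocentre is created, and the alkene geometry (a mixture is expected, drawn all-E) is irrelevant because all three alkenes are hydrogenated in step 2. The step needs selectivity in the number of inserted units and in keeping the alkenes in place: the first rests only on the one-to-two feed, the slow addition of 2 and the concentration, so the homologues differing by C8H14 must be separated by size and the lower ones recycled; the second is secured by 1,4-benzoquinone, which should suppress ruthenium hydride alkene migration that would change the carbon count by single CH2 units.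

**Step 2**
Reactants: 4 (10E,18E,26E)-oxacyclotritriaconta-10,18,26-trien-2-one (any mixture of alkene geometries)
Product: 5 oxacyclotritriacontan-2-one (dotriacontan-32-olide)
Conditions: H2 (1 atm), 10% Pd/C, EtOAc/THF, rt to 40 °C
Reagents that add atoms: none
Why: Heterogeneous catalytic hydrogenation on palladium should saturate the three unhindered 1,2-disubstituted alkenes whatever their geometry while the lactone stays inert under neutral conditions, so every isomer of 4 converges on 5.

**Compound list**
1 | (E)-oxacycloheptadec-10-en-2-one (isoambrettolide, (E)-hexadec-9-en-16-olide) | O=C1CCCCCCC/C=C/CCCCCCO1 | starting material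
2 | cis-cyclooctene | C1CC/C=C\CCC1 | starting material
3 | (10E,18E)-oxacyclopentacosa-10,18-dien-2-one (drawn all-E; 25-membered mono-insertion lactone) | O=C1CCCCCCC/C=C/CCCCCC/C=C/CCCCCCO1 | intermediate
4 | (10E,18E,26E)-oxacyclotritriaconta-10,18,26-trien-2-one (drawn all-E; mixture of geometries expected) | O=C1CCCCCCC/C=C/CCCCCC/C=C/CCCCCC/C=C/CCCCCCO1 | intermediate
5 | oxacyclotritriacontan-2-one (dotriacontan-32-olide) | O=C1CCCCCCCCCCCCCCCCCCCCCCCCCCCCCCCO1 | target

**Totals**
Total step count: 2. Longest linear sequence: 2 (1 → 4 → 5).

**Steps most likely to fail** (the route has only two steps; both are ranked)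

1. Step 1. The number of cyclooctene units taken up is controlled only statistically. Ring–ring redistribution may drain the mixture toward the smallest strain-free rings, cyclooctene may cyclooligomerise without engaging the lactone alkene, or the homologues may not be resolved by size, leaving too little pure C32 triene. The fallback uses known chemistry only, sets out from 1 and rejoins the route at 5; it is a C16 + C16 Wittig union followed by macrolactonisation. Methanolysis of 1 (NaOMe cat., MeOH, reflux) should give methyl (E)-16-hydroxyhexadec-9-enoate F1. Appel bromination (CBr4, PPh3, CH2Cl2, 0 °C) should give methyl (E)-16-bromohexadec-9-enoate F2, and heating with PPh3 in MeCN should give [(E)-16-methoxy-16-oxohexadec-7-en-1-yl]triphenylphosphonium bromide F3. A second portion of 1 is half-reduced (i-Bu2AlH, CH2Cl2, −78 °C, aqueous work-up) to (E)-16-hydroxyhexadec-9-enal F4. The ylide from F3 (NaN(SiMe3)2, THF, −78 °C to rt, in excess to absorb the free hydroxyl) and F4 should give methyl (9E,16Z,25E)-32-hydroxydotriaconta-9,16,25-trienoate F5. Saponification (LiOH, THF/MeOH/H2O; then aq. HCl) should give (9E,16Z,25E)-32-hydroxydotriaconta-9,16,25-trienoic acid F6. Yamaguchi macrolactonisation (2,4,6-trichlorobenzoyl chloride, Et3N, THF; then slow addition to DMAP, toluene, reflux) should give (10E,17Z,26E)-oxacyclotritriaconta-10,17,26-trien-2-one F7. F7 is a positional isomer of 4, and the conditions of step 2 (H2, Pd/C) should convert it into 5.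

2. Step 2. Hydrogen uptake may stall before all three alkenes are saturated, through poisoning of the palladium surface by ruthenium or quinone residues carried over from step 1 or through deposition of the waxy, partly saturated lactone on the catalyst. The fallback sets out from 4 and returns at 5 and replaces surface catalysis by a metal-free concerted hydrogen transfer: diimide generated in situ (p-toluenesulfonyl hydrazide in excess, NaOAc, DME/H2O, reflux) should reduce the three disubstituted alkenes without touching the lactone. No new compound is made.

**Further compounds**
F1 | step 1 | methyl (E)-16-hydroxyhexadec-9-enoate | COC(=O)CCCCCCC/C=C/CCCCCCO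
F2 | step 1 | methyl (E)-16-bromohexadec-9-enoate | COC(=O)CCCCCCC/C=C/CCCCCCBr
F3 | step 1 | [(E)-16-methoxy-16-oxohexadec-7-en-1-yl]triphenylphosphonium bromide | COC(=O)CCCCCCC/C=C/CCCCCC[P+](c1ccccc1)(c1ccccc1)c1ccccc1.[Br-]
F4 | step 1 | (E)-16-hydroxyhexadec-9-enal | O=CCCCCCCC/C=C/CCCCCCO
F5 | step 1 | methyl (9E,16Z,25E)-32-hydroxydotriaconta-9,16,25-trienoate | COC(=O)CCCCCCC/C=C/CCCCC/C=C\CCCCCCC/C=C/CCCCCCO
F6 | step 1 | (9E,16Z,25E)-32-hydroxydotriaconta-9,16,25-trienoic acid | OC(=O)CCCCCCC/C=C/CCCCC/C=C\CCCCCCC/C=C/CCCCCCO
F7 | step 1 | (10E,17Z,26E)-oxacyclotritriaconta-10,17,26-trien-2-one | O=C1CCCCCCC/C=C/CCCCC/C=C\CCCCCCC/C=C/CCCCCCO1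
F0 | step 2 | none | none
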